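**Retrosynthetic overview**

1. Target 29 ⇐ 13‑alcohol 28 (acetylation) ⇐ tertiary cyclobutyl hydroperoxide 25 by Criegee rearrangement. One oxygen is inserted into the C1–C4 ring‑fusion bond, so the cyclobutane (C1–C2–C3–C4) becomes the oxolane and the cyclooctene carbocycle (C1, C10, C9, C8, C7, C6, C5, C4) becomes the nine‑membered oxacycle (O, C1, C10, C9, C8, C7, C6, C5, C4) in the same event.
2. Enabling feature: C1 carries the O–O group and is bonded to quaternary, allylic C4 through a bond shared by the strained four‑membered ring and the eight‑membered ring. C4 migrates to oxygen with retention, four‑ring strain drives it, and the new bridge fixes the C1 hemiketal.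
3. Eight‑membered ring: intramolecular vinylogous Mukaiyama aldol/β‑elimination (C5=C6) of aldehyde 21. C7–C8 comes from Ni/Cr coupling of aldehyde 12 with bromobutenolide 16. C1–C10 comes from homoaldol addition of a titanated crotyl carbamate to cyclobutanone 4.
4. Cyclobutanone 4 (C4 stereocentre) comes from allenylcyclopropanol 3 by enantioselective gold‑catalysed ring expansion; the side‑chain acid 19 comes from methyl (R)‑2‑methylglycidate.
5. Order of ring formation: cyclopropane → cyclobutane (step 2); butenolide (bought as tetronic acid); cyclooctene (step 14); oxolane and nine‑membered oxacycle together (step 16).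

Key step: step 16

Remark: locants C1–C15 are the germacrane locants of the target (C1 hemiketal carbon, C4 methyl‑bearing ether carbon, C6/C7/C11/C12 butenolide, C8 acyloxy carbon, C10 the CH–CH3, C13 the CH2O carbon); "1,4‑cyclo" means an extra C1–C4 bond (cyclobutane C1–C2–C3–C4); compounds 1, 2, 5, 6, 13 and 18 are taken as catalogue compounds.

**Route**

Step 1
Reactants: 1 1‑ethoxycyclopropan‑1‑ol (cyclopropanone ethyl hemiketal); 2 1‑bromobut‑2‑yne
Product: 3 1‑(buta‑2,3‑dien‑2‑yl)cyclopropan‑1‑ol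
Conditions: In powder, THF/H2O, 25 °C
Reagents that add atoms: none
Why: Barbier‑type addition in which the cyclopropanone released from the hemiketal is captured by the γ‑methylpropargyl indium species in the SE2' sense, which should give the allenyl carbinol with the methyl group on the allene carbon next to the carbinol (indium‑mediated allenylation with γ‑substituted propargyl bromides); no stereocentre is formed.

Step 2
Reactants: 3 1‑(buta‑2,3‑dien‑2‑yl)cyclopropan‑1‑ol
Product: 4 (2R)‑2‑ethenyl‑2‑methylcyclobutan‑1‑one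
Conditions: (MeO‑DTBM‑BIPHEP)(AuCl)2 (2.5 mol %), Na[B(3,5‑(CF3)2C6H3)4] (5 mol %), ClCH2CH2Cl, −30 °C
Reagents that add atoms: none
Why: Enantioselective gold‑catalysed ring expansion of a 1‑allenylcyclopropanol (semipinacol‑type 1,2‑alkyl shift onto the allene activated by monovalent gold, then protodeauration) should give the 2‑vinylcyclobutanone; the quaternary centre C4 is set by the chiral bisphosphine, the ligand antipode being chosen as the one expected to deliver (R)‑4.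

Step 3
Reactants: 5 (2E)‑but‑2‑en‑1‑ol; 6 N,N‑di(propan‑2‑yl)carbamoyl chloride
Product: 7 (2E)‑but‑2‑en‑1‑yl N,N‑di(propan‑2‑yl)carbamate
Conditions: NaH, THF, 0 → 65 °C
Reagents that add atoms: none
Why: O‑carbamoylation of the alkoxide (acyl substitution) gives the carbamate needed for sparteine‑directed lithiation; no stereocentre is formed.

Step 4
Reactants: 4 (2R)‑2‑ethenyl‑2‑methylcyclobutan‑1‑one; 7 (2E)‑but‑2‑en‑1‑yl N,N‑di(propan‑2‑yl)carbamate
Product: 9 (1Z,3R)‑3‑[(1R,2R)‑2‑ethenyl‑1‑hydroxy‑2‑methylcyclobutyl]but‑1‑en‑1‑yl N,N‑di(propan‑2‑yl)carbamate, via allyltitanium carbamate 8 (not isolated)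
Conditions: 7, s‑BuLi, (+)‑sparteine, pentane/cyclohexane, −78 °C; Ti(OiPr)4, −78 °C; then 4, −78 → −20 °C; aq. work‑up
Reagents that add atoms: none
Why: Hoppe homoaldol reaction: sparteine‑mediated lithiation and invertive transmetalation should give the (S)‑allyltitanium 8, which adds through its methyl‑bearing γ‑carbon in a chair Zimmerman–Traxler transition state with the quaternary C4 side of the ketone equatorial; this sets C10 (R) and C1 (R, the C10 arm cis to the vinyl arm on C4) under reagent control, the methyl and vinyl groups on C4 being too similar in size to override it, and leaves C8 as a Z enol carbamate.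

Step 5
Reactants: 9 (1Z,3R)‑3‑[(1R,2R)‑2‑ethenyl‑1‑hydroxy‑2‑methylcyclobutyl]but‑1‑en‑1‑yl N,N‑di(propan‑2‑yl)carbamate
Product: 10 (1Z,3R)‑3‑[(1R,2R)‑2‑ethenyl‑2‑methyl‑1‑(triethylsilyloxy)cyclobutyl]but‑1‑en‑1‑yl N,N‑di(propan‑2‑yl)carbamate
Conditions: TESOTf, 2,6‑lutidine, CH2Cl2, −78 → 0 °C
Reagents that add atoms: triethylsilyl trifluoromethanesulfonate, CC[Si](CC)(CC)OS(=O)(=O)C(F)(F)F
Why: Silylation of the hindered tertiary alcohol with a silyl triflate and a hindered base prevents lactol formation with the C8 aldehyde that is unmasked next; no stereocentre is touched.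

Step 6
Reactants: 10 (1Z,3R)‑3‑[(1R,2R)‑2‑ethenyl‑2‑methyl‑1‑(triethylsilyloxy)cyclobutyl]but‑1‑en‑1‑yl N,N‑di(propan‑2‑yl)carbamate
Product: 12 (3R)‑3‑[(1R,2R)‑2‑ethenyl‑2‑methyl‑1‑(triethylsilyloxy)cyclobutyl]butanal, via lithium enolate 11 (not isolated)
Conditions: MeLi (2.2 equiv), THF, −78 → 0 °C; then AcOH, −78 °C
Reagents that add atoms: none
Why: Addition–elimination of methyllithium at the enol carbamate carbonyl releases the lithium enolate 11, whose protonation gives the aldehyde (the usual deblocking of homoaldol enol carbamates); C10 is not enolisable and stays as set.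

Step 7
Reactants: 13 tetronic acid (4‑hydroxyfuran‑2(5H)‑one)
Product: 14 4‑bromo‑2‑oxo‑2,5‑dihydrofuran‑3‑carbaldehyde
Conditions: PBr3, DMF, CHCl3, 0 → 60 °C; then ice‑water
Reagents that add atoms: phosphorus tribromide, BrP(Br)Br; N,N‑dimethylformamide, CN(C)C=O; water, O
Why: Vilsmeier–Haack haloformylation of a cyclic 1,3‑dicarbonyl enol: C3 is formylated by the bromoiminium reagent and the enol OH is replaced by bromide; no stereocentre is formed.

Step 8
Reactants: 14 4‑bromo‑2‑oxo‑2,5‑dihydrofuran‑3‑carbaldehyde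
Product: 15 4‑bromo‑3‑(hydroxymethyl)furan‑2(5H)‑one
Conditions: NaBH(OAc)3, AcOH, THF, 0 → 25 °C
Reagents that add atoms: none
Why: The mild, non‑basic acyloxyborohydride should reduce only the aldehyde and leave the lactone and the vinylogous acyl bromide untouched; no stereocentre is formed.

Step 9
Reactants: 15 4‑bromo‑3‑(hydroxymethyl)furan‑2(5H)‑one
Product: 16 4‑bromo‑3‑[(triethylsilyloxy)methyl]furan‑2(5H)‑one
Conditions: TESOTf, 2,6‑lutidine, CH2Cl2, −78 °C
Reagents that add atoms: triethylsilyl trifluoromethanesulfonate, CC[Si](CC)(CC)OS(=O)(=O)C(F)(F)F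
Why: Silylation with a hindered base avoids displacement of the β‑bromide by a nucleophilic amine; a silyl ether is carried at C13 instead of the acetate because an acyloxy group there would be lost by β‑elimination when the butenolide is enolised in step 14.

Step 10
Reactants: 12 (3R)‑3‑[(1R,2R)‑2‑ethenyl‑2‑methyl‑1‑(triethylsilyloxy)cyclobutyl]butanal; 16 4‑bromo‑3‑[(triethylsilyloxy)methyl]furan‑2(5H)‑one
Product: 17 4‑{(1S,3R)‑3‑[(1R,2R)‑2‑ethenyl‑2‑methyl‑1‑(triethylsilyloxy)cyclobutyl]‑1‑hydroxybutyl}‑3‑[(triethylsilyloxy)methyl]furan‑2(5H)‑one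
Conditions: CrCl2, chiral oxazoline–sulfonamide ligand [(R)‑N‑{2‑[4‑(propan‑2‑yl)‑4,5‑dihydro‑1,3‑oxazol‑2‑yl]‑6‑methylphenyl}methanesulfonamide], Et3N, NiCl2 (cat.), THF, 25 °C
Reagents that add atoms: none
Why: Nozaki–Hiyama–Kishi reaction: oxidative addition of the β‑bromobutenolide to nickel, transmetalation to chromium and addition of the alkenylchromium to the aldehyde form C7–C8 without base; the C8 configuration (S) is to be set by the chiral sulfonamide ligand on chromium (reagent control, the C10 centre being too remote to help).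

Step 11
Reactants: 18 methyl (2R)‑2‑methyloxirane‑2‑carboxylate
Product: 19 (2S)‑3‑chloro‑2‑hydroxy‑2‑methylpropanoic acid
Conditions: conc. aq. HCl, 0 °C, then 60 °C
Reagents that add atoms: hydrogen chloride, Cl; water, O
Why: Chloride opens the protonated glycidate at the unhindered CH2 (SN2, the tertiary centre is untouched) and the methyl ester is hydrolysed by acid; the change of descriptor from R to S is only a change of priorities.

Step 12
Reactants: 17 4‑{(1S,3R)‑3‑[(1R,2R)‑2‑ethenyl‑2‑methyl‑1‑(triethylsilyloxy)cyclobutyl]‑1‑hydroxybutyl}‑3‑[(triethylsilyloxy)methyl]furan‑2(5H)‑one; 19 (2S)‑3‑chloro‑2‑hydroxy‑2‑methylpropanoic acid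
Product: 20 (1S,3R)‑3‑[(1R,2R)‑2‑ethenyl‑2‑methyl‑1‑(triethylsilyloxy)cyclobutyl]‑1‑{5‑oxo‑4‑[(triethylsilyloxy)methyl]‑2,5‑dihydrofuran‑3‑yl}butyl (2S)‑3‑chloro‑2‑hydroxy‑2‑methylpropanoate
Conditions: EDC·HCl, DMAP (cat.), CH2Cl2, 0 °C
Reagents that add atoms: none
Why: Steglich esterification of the secondary allylic C8 alcohol, the hindered tertiary α‑hydroxyl of the acid not competing; it is run directly after step 10 to forestall translactonisation onto the C8 oxygen, and C8 keeps its configuration.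

Step 13
Reactants: 20 (1S,3R)‑3‑[(1R,2R)‑2‑ethenyl‑2‑methyl‑1‑(triethylsilyloxy)cyclobutyl]‑1‑{5‑oxo‑4‑[(triethylsilyloxy)methyl]‑2,5‑dihydrofuran‑3‑yl}butyl (2S)‑3‑chloro‑2‑hydroxy‑2‑methylpropanoate
Product: 21 (1S,3R)‑3‑[(1R,2S)‑2‑formyl‑2‑methyl‑1‑(triethylsilyloxy)cyclobutyl]‑1‑{5‑oxo‑4‑[(triethylsilyloxy)methyl]‑2,5‑dihydrofuran‑3‑yl}butyl (2S)‑3‑chloro‑2‑hydroxy‑2‑methylpropanoate
Conditions: O3, CH2Cl2, −78 °C; then Me2S
Reagents that add atoms: ozone, [O-][O+]=O
Why: Ozonolysis of the monosubstituted vinyl group, the tetrasubstituted ester‑conjugated butenolide alkene being far slower toward ozone, unmasks the non‑enolisable C5 aldehyde; C4 is unchanged in space (its descriptor changes by priority only).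

Step 14
Reactants: 21 (1S,3R)‑3‑[(1R,2S)‑2‑formyl‑2‑methyl‑1‑(triethylsilyloxy)cyclobutyl]‑1‑{5‑oxo‑4‑[(triethylsilyloxy)methyl]‑2,5‑dihydrofuran‑3‑yl}butyl (2S)‑3‑chloro‑2‑hydroxy‑2‑methylpropanoate
Product: 24 (1R,4R,5E,8S,10R)‑8‑{[(2S)‑3‑chloro‑2‑methyl‑2‑(trimethylsilyloxy)propanoyl]oxy}‑1,13‑bis(triethylsilyloxy)‑1,4‑cyclogermacra‑5,7(11)‑dien‑6,12‑olide, via silyloxyfuran 22 (not isolated), via aldol silyl ether 23 (not isolated)
Conditions: TMSOTf, Et3N, CH2Cl2 (high dilution), −78 → 0 °C; then DBU, 25 °C; NaHCO3 work‑up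
Reagents that add atoms: trimethylsilyl trifluoromethanesulfonate, C[Si](C)(C)OS(=O)(=O)C(F)(F)F
Why: One‑pot soft enolisation, vinylogous Mukaiyama aldol and E1cB elimination: the butenolide is silylated to 2‑silyloxyfuran 22, whose γ‑carbon C6 adds to the silyl‑triflate‑activated C5 aldehyde and closes the eight‑membered ring across the cis arms of the cyclobutane, and DBU then eliminates silanol from 23 to give the dienol lactone, whose 5E geometry (C4 cis to C7) is the only one the eight‑membered ring allows; the side‑chain tertiary OH is silylated in passing.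

Step 15
Reactants: 24 (1R,4R,5E,8S,10R)‑8‑{[(2S)‑3‑chloro‑2‑methyl‑2‑(trimethylsilyloxy)propanoyl]oxy}‑1,13‑bis(triethylsilyloxy)‑1,4‑cyclogermacra‑5,7(11)‑dien‑6,12‑olide
Product: 25 (4R,5E,8S,10R)‑8‑{[(2S)‑3‑chloro‑2‑hydroxy‑2‑methylpropanoyl]oxy}‑1‑hydroperoxy‑13‑hydroxy‑1,4‑cyclogermacra‑5,7(11)‑dien‑6,12‑olide (C1 epimers)
Conditions: 50% aq. H2O2 (large excess), H2SO4 (cat.), THF, 0 °C
Reagents that add atoms: hydrogen peroxide, OO
Why: Acid‑catalysed perhydrolysis of a tertiary alcohol (SN1): the three silyl ethers are hydrolysed and the tertiary cyclobutyl cation at C1 is captured by hydrogen peroxide present in large excess; the configuration at C1 does not matter because C1 becomes trigonal in step 16, and any Hock rearrangement already induced by the acid would lead to the same hemiketal 28.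

Step 16
Reactants: 25 (4R,5E,8S,10R)‑8‑{[(2S)‑3‑chloro‑2‑hydroxy‑2‑methylpropanoyl]oxy}‑1‑hydroperoxy‑13‑hydroxy‑1,4‑cyclogermacra‑5,7(11)‑dien‑6,12‑olide (C1 epimers)
Product: 28 (1S,4R,5E,8S,10R)‑8‑{[(2S)‑3‑chloro‑2‑hydroxy‑2‑methylpropanoyl]oxy}‑1,4‑epoxy‑1,13‑dihydroxygermacra‑5,7(11)‑dien‑6,12‑olide, via peroxy trifluoroacetate 26 (not isolated), via bridgehead trifluoroacetate 27 (not isolated)
Conditions: (CF3CO)2O, CH2Cl2, −40 → 0 °C; then aq. NaHCO3, THF, 0 °C
Reagents that add atoms: water, O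
Why: Criegee rearrangement: O‑trifluoroacetylation of the hydroperoxide gives perester 26, whose O–O bond ionises with concerted 1,2‑shift of C4 from C1 to the proximal oxygen, the bridgehead oxocarbenium ion is captured by trifluoroacetate (27), and the ketal ester is hydrolysed on work‑up to the hemiketal. The closest known reaction types are the Criegee rearrangement of ring‑fusion tertiary peresters (9‑decalyl perester to 1,6‑epoxycyclodecyl ester) and the strain‑driven Baeyer–Villiger expansion of cyclobutanones. No ring is closed by cyclisation: the oxolane arises from the cyclobutane (four to five atoms) and the nine‑membered oxacycle from the cyclooctene (eight to nine atoms) by insertion of one oxygen into their shared C1–C4 bond. C4 migrates with retention (suprafacial shift), and C1 is fixed by the bridge, since the bridgehead oxocarbenium ion can only be attacked on the face outside the C1–O–C4 bridge. The step needs migration of C4 rather than C2 or C10; C4 is the only quaternary and allylic neighbour of C1, so its migratory aptitude is by far the highest, and its shift, unlike that of C10, releases the four‑ring strain. The dienol lactone, the ester and the chlorohydrin should be inert to the anhydride at low temperature, and the C13 trifluoroacetate formed in passing is cleaved in the same work‑up.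

Step 17
Reactants: 28 (1S,4R,5E,8S,10R)‑8‑{[(2S)‑3‑chloro‑2‑hydroxy‑2‑methylpropanoyl]oxy}‑1,4‑epoxy‑1,13‑dihydroxygermacra‑5,7(11)‑dien‑6,12‑olide
Product: 29 (1S,4R,5E,8S,10R)‑13‑acetoxy‑8‑{[(2S)‑3‑chloro‑2‑hydroxy‑2‑methylpropanoyl]oxy}‑1,4‑epoxy‑1‑hydroxygermacra‑5,7(11)‑dien‑6,12‑olide (CNP0414417.1)
Conditions: Ac2O (1.2 equiv), pyridine, CH2Cl2, 0 °C
Reagents that add atoms: acetic anhydride, CC(=O)OC(C)=O
Why: Selective O‑acetylation of the primary allylic C13 alcohol; the tertiary hemiketal OH and the tertiary side‑chain OH should not react under these conditions.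

**Compound list**

1 | 1‑ethoxycyclopropan‑1‑ol | CCOC1(O)CC1 | starting material
2 | 1‑bromobut‑2‑yne | CC#CCBr | starting material
3 | 1‑(buta‑2,3‑dien‑2‑yl)cyclopropan‑1‑ol | CC(=C=C)C1(O)CC1 | intermediate
4 | (2R)‑2‑ethenyl‑2‑methylcyclobutan‑1‑one | C=C[C@@]1(C)CCC1=O | intermediate
5 | (2E)‑but‑2‑en‑1‑ol | C/C=C/CO | starting material
6 | N,N‑di(propan‑2‑yl)carbamoyl chloride | CC(C)N(C(C)C)C(Cl)=O | starting material
7 | (2E)‑but‑2‑en‑1‑yl N,N‑di(propan‑2‑yl)carbamate | C/C=C/COC(=O)N(C(C)C)C(C)C | intermediate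
8 | [(1S,2E)‑1‑{[di(propan‑2‑yl)carbamoyl]oxy}but‑2‑en‑1‑yl]tri(propan‑2‑olato)titanium | C/C=C/[C@@H](OC(=O)N(C(C)C)C(C)C)[Ti](OC(C)C)(OC(C)C)OC(C)C | intermediate (not isolated)
9 | (1Z,3R)‑3‑[(1R,2R)‑2‑ethenyl‑1‑hydroxy‑2‑methylcyclobutyl]but‑1‑en‑1‑yl N,N‑di(propan‑2‑yl)carbamate | C=C[C@@]1(C)CC[C@@]1(O)[C@H](C)/C=C\OC(=O)N(C(C)C)C(C)C | intermediate
10 | (1Z,3R)‑3‑[(1R,2R)‑2‑ethenyl‑2‑methyl‑1‑(triethylsilyloxy)cyclobutyl]but‑1‑en‑1‑yl N,N‑di(propan‑2‑yl)carbamate | C=C[C@@]1(C)CC[C@@]1(O[Si](CC)(CC)CC)[C@H](C)/C=C\OC(=O)N(C(C)C)C(C)C | intermediate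
11 | lithium (1Z,3R)‑3‑[(1R,2R)‑2‑ethenyl‑2‑methyl‑1‑(triethylsilyloxy)cyclobutyl]but‑1‑en‑1‑olate | C=C[C@@]1(C)CC[C@@]1(O[Si](CC)(CC)CC)[C@H](C)/C=C\[O-].[Li+] | intermediate (not isolated)
12 | (3R)‑3‑[(1R,2R)‑2‑ethenyl‑2‑methyl‑1‑(triethylsilyloxy)cyclobutyl]butanal | C=C[C@@]1(C)CC[C@@]1(O[Si](CC)(CC)CC)[C@H](C)CC=O | intermediate
13 | tetronic acid (4‑hydroxyfuran‑2(5H)‑one) | OC1=CC(=O)OC1 | starting material
14 | 4‑bromo‑2‑oxo‑2,5‑dihydrofuran‑3‑carbaldehyde | O=CC1=C(Br)COC1=O | intermediate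
15 | 4‑bromo‑3‑(hydroxymethyl)furan‑2(5H)‑one | OCC1=C(Br)COC1=O | intermediate
16 | 4‑bromo‑3‑[(triethylsilyloxy)methyl]furan‑2(5H)‑one | CC[Si](CC)(CC)OCC1=C(Br)COC1=O | intermediate
17 | 4‑{(1S,3R)‑3‑[(1R,2R)‑2‑ethenyl‑2‑methyl‑1‑(triethylsilyloxy)cyclobutyl]‑1‑hydroxybutyl}‑3‑[(triethylsilyloxy)methyl]furan‑2(5H)‑one | C=C[C@@]1(C)CC[C@@]1(O[Si](CC)(CC)CC)[C@H](C)C[C@H](O)C2=C(CO[Si](CC)(CC)CC)C(=O)OC2 | intermediate
18 | methyl (2R)‑2‑methyloxirane‑2‑carboxylate | C[C@@]1(CO1)C(=O)OC | starting material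
19 | (2S)‑3‑chloro‑2‑hydroxy‑2‑methylpropanoic acid | C[C@@](O)(CCl)C(O)=O | intermediate
20 | (1S,3R)‑3‑[(1R,2R)‑2‑ethenyl‑2‑methyl‑1‑(triethylsilyloxy)cyclobutyl]‑1‑{5‑oxo‑4‑[(triethylsilyloxy)methyl]‑2,5‑dihydrofuran‑3‑yl}butyl (2S)‑3‑chloro‑2‑hydroxy‑2‑methylpropanoate | C=C[C@@]1(C)CC[C@@]1(O[Si](CC)(CC)CC)[C@H](C)C[C@H](OC(=O)[C@](C)(O)CCl)C2=C(CO[Si](CC)(CC)CC)C(=O)OC2 | intermediate
21 | (1S,3R)‑3‑[(1R,2S)‑2‑formyl‑2‑methyl‑1‑(triethylsilyloxy)cyclobutyl]‑1‑{5‑oxo‑4‑[(triethylsilyloxy)methyl]‑2,5‑dihydrofuran‑3‑yl}butyl (2S)‑3‑chloro‑2‑hydroxy‑2‑methylpropanoate | O=C[C@@]1(C)CC[C@@]1(O[Si](CC)(CC)CC)[C@H](C)C[C@H](OC(=O)[C@](C)(O)CCl)C2=C(CO[Si](CC)(CC)CC)C(=O)OC2 | intermediate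
22 | 2‑(trimethylsilyloxy)furan of 21 with the side‑chain OH as trimethylsilyl ether | O=C[C@@]1(C)CC[C@@]1(O[Si](CC)(CC)CC)[C@H](C)C[C@H](OC(=O)[C@](C)(O[Si](C)(C)C)CCl)c2coc(O[Si](C)(C)C)c2CO[Si](CC)(CC)CC | intermediate (not isolated)
23 | 5‑(trimethylsilyloxy)‑5,6‑dihydro analogue of 24 (eight‑membered ring closed, C5/C6 epimers) | CC[Si](CC)(CC)OCC1=C2C(OC1=O)C(O[Si](C)(C)C)[C@@]3(C)CC[C@@]3(O[Si](CC)(CC)CC)[C@H](C)C[C@@H]2OC(=O)[C@](C)(O[Si](C)(C)C)CCl | intermediate (not isolated)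
24 | (1R,4R,5E,8S,10R)‑8‑{[(2S)‑3‑chloro‑2‑methyl‑2‑(trimethylsilyloxy)propanoyl]oxy}‑1,13‑bis(triethylsilyloxy)‑1,4‑cyclogermacra‑5,7(11)‑dien‑6,12‑olide | CC[Si](CC)(CC)OCC1=C2/C(=C\[C@@]3(C)CC[C@@]3(O[Si](CC)(CC)CC)[C@H](C)C[C@@H]2OC(=O)[C@](C)(O[Si](C)(C)C)CCl)OC1=O | intermediate
25 | (4R,5E,8S,10R)‑8‑{[(2S)‑3‑chloro‑2‑hydroxy‑2‑methylpropanoyl]oxy}‑1‑hydroperoxy‑13‑hydroxy‑1,4‑cyclogermacra‑5,7(11)‑dien‑6,12‑olide (C1 epimers) | OCC1=C2/C(=C\[C@@]3(C)CCC3(OO)[C@H](C)C[C@@H]2OC(=O)[C@](C)(O)CCl)OC1=O | intermediate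
26 | 1‑(trifluoroacetylperoxy)‑13‑(trifluoroacetoxy) derivative of 25 | O=C(OCC1=C2/C(=C\[C@@]3(C)CCC3(OOC(=O)C(F)(F)F)[C@H](C)C[C@@H]2OC(=O)[C@](C)(O)CCl)OC1=O)C(F)(F)F | intermediate (not isolated)
27 | 1,13‑bis(trifluoroacetate) of 28 (bridgehead ketal ester) | O=C(OCC1=C2/C(=C\[C@@]3(C)CC[C@](OC(=O)C(F)(F)F)(O3)[C@H](C)C[C@@H]2OC(=O)[C@](C)(O)CCl)OC1=O)C(F)(F)F | intermediate (not isolated)
28 | (1S,4R,5E,8S,10R)‑8‑{[(2S)‑3‑chloro‑2‑hydroxy‑2‑methylpropanoyl]oxy}‑1,4‑epoxy‑1,13‑dihydroxygermacra‑5,7(11)‑dien‑6,12‑olide | OCC1=C2/C(=C\[C@@]3(C)CC[C@](O)(O3)[C@H](C)C[C@@H]2OC(=O)[C@](C)(O)CCl)OC1=O | intermediate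
29 | (1S,4R,5E,8S,10R)‑13‑acetoxy‑8‑{[(2S)‑3‑chloro‑2‑hydroxy‑2‑methylpropanoyl]oxy}‑1,4‑epoxy‑1‑hydroxygermacra‑5,7(11)‑dien‑6,12‑olide (CNP0414417.1) | CC(=O)OCC1=C2/C(=C\[C@@]3(C)CC[C@](O)(O3)[C@H](C)C[C@@H]2OC(=O)[C@](C)(O)CCl)OC1=O | target

**Step count**

Total step count: 17. Longest linear sequence: 12 steps (1, 2, 4, 5, 6, 10, 12, 13, 14, 15, 16, 17).

**Three steps most likely to fail**

Step 15 (perhydrolysis). What may go wrong: the tertiary cyclobutyl cation at C1 may undergo a 1,2‑hydride shift from C10, a Wagner–Meerwein shift of a ring bond or of the C5 alkenyl group, or loss of a proton, before hydrogen peroxide captures it. The fallback avoids the cation and sets out from 24. HF·pyridine in THF removes the three silyl groups and gives the free cyclobutanol (4R,5E,8S,10R)‑8‑{[(2S)‑3‑chloro‑2‑hydroxy‑2‑methylpropanoyl]oxy}‑1,13‑dihydroxy‑1,4‑cyclogermacra‑5,7(11)‑dien‑6,12‑olide F1. Co(acac)2 under O2 (cobalt‑catalysed aerobic oxidative ring expansion of cyclobutanols: alkoxyl radical, β‑scission of C1–C4, capture of the C4 radical by O2, closure onto the C1 ketone) should give the bridged 1,2‑dioxan‑3‑ol (1,4‑epidioxy hemiketal) F2. PPh3 then reduces the O–O bond and the 4‑hydroxy ketone closes to the hemiketal, so the fallback comes back to the route at 28 and bypasses steps 15 and 16. In this variant the ten‑membered peroxide ring contracts to the nine‑membered oxacycle; C4 is re‑formed from a radical, so its epimer may have to be separated.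

Step 14 (ring closure). What may go wrong: slow closure of the eight‑membered ring, so that intermolecular aldol oligomerisation wins, or β‑elimination of the C13 silyloxy group from the enolised butenolide. The fallback closes the ring by a Wittig reaction and sets out from 20. TMSOTf/Et3N followed by N‑bromosuccinimide at −78 °C should give the γ‑bromobutenolide (C6 bromide, side‑chain OH silylated) F3. PPh3 converts it into the C6 triphenylphosphonium bromide F4, and ozonolysis (Me2S work‑up) of the vinyl group gives the C5 aldehyde phosphonium salt F5. Et3N at high dilution then closes the ring by an intramolecular Wittig reaction, and the fallback comes back to the route at 24.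

Step 10 (Ni/Cr coupling). What may go wrong: poor facial selectivity at C8, and translactonisation of the new alcohol onto the lactone carbonyl. The fallback sets the stereocentre by ketone reduction and sets out from 12 (with 16). Coupling with CrCl2/NiCl2 in DMSO without the chiral ligand gives 17 together with its C8 epimer; Dess–Martin periodinane oxidises the mixture to the C8 ketone 4‑{(3R)‑3‑[(1R,2R)‑2‑ethenyl‑2‑methyl‑1‑(triethylsilyloxy)cyclobutyl]butanoyl}‑3‑[(triethylsilyloxy)methyl]furan‑2(5H)‑one F6. Corey–Bakshi–Shibata reduction with the (R)‑methyl oxazaborolidine and catecholborane (butenolide as the large group) should give the (S)‑alcohol, and the fallback comes back to the route at 17.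

Further compounds
F1 | step 15 | (4R,5E,8S,10R)‑8‑{[(2S)‑3‑chloro‑2‑hydroxy‑2‑methylpropanoyl]oxy}‑1,13‑dihydroxy‑1,4‑cyclogermacra‑5,7(11)‑dien‑6,12‑olide (free cyclobutanol) | OCC1=C2/C(=C\[C@@]3(C)CC[C@@]3(O)[C@H](C)C[C@@H]2OC(=O)[C@](C)(O)CCl)OC1=O
F2 | step 15 | 1,4‑epidioxy‑1,13‑dihydroxy analogue of 28 (bridged 1,2‑dioxan‑3‑ol, C1–O–O–C4) | OCC1=C2/C(=C\C3(C)CCC(O)(OO3)[C@H](C)C[C@@H]2OC(=O)[C@](C)(O)CCl)OC1=O
F3 | step 14 | 6‑bromo derivative of 20 with the side‑chain OH as trimethylsilyl ether (γ‑bromobutenolide, C6 epimers) | C=C[C@@]1(C)CC[C@@]1(O[Si](CC)(CC)CC)[C@H](C)C[C@H](OC(=O)[C@](C)(O[Si](C)(C)C)CCl)C2=C(CO[Si](CC)(CC)CC)C(=O)OC2Br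
F4 | step 14 | C6 triphenylphosphonium bromide from F3 | C=C[C@@]1(C)CC[C@@]1(O[Si](CC)(CC)CC)[C@H](C)C[C@H](OC(=O)[C@](C)(O[Si](C)(C)C)CCl)C2=C(CO[Si](CC)(CC)CC)C(=O)OC2[P+](c3ccccc3)(c3ccccc3)c3ccccc3.[Br-]
F5 | step 14 | C5 aldehyde of F4 (vinyl group cleaved) | O=C[C@@]1(C)CC[C@@]1(O[Si](CC)(CC)CC)[C@H](C)C[C@H](OC(=O)[C@](C)(O[Si](C)(C)C)CCl)C2=C(CO[Si](CC)(CC)CC)C(=O)OC2[P+](c3ccccc3)(c3ccccc3)c3ccccc3.[Br-]
F6 | step 10 | 4‑{(3R)‑3‑[(1R,2R)‑2‑ethenyl‑2‑methyl‑1‑(triethylsilyloxy)cyclobutyl]butanoyl}‑3‑[(triethylsilyloxy)methyl]furan‑2(5H)‑one | C=C[C@@]1(C)CC[C@@]1(O[Si](CC)(CC)CC)[C@H](C)CC(=O)C2=C(CO[Si](CC)(CC)CC)C(=O)OC2
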